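The trap in this flask is to read its late excess as the catalyst's selectivity: a racemate used up to the end without exchange gives racemic product, however selective the catalyst.

common to all: left-handed substrate 0.80 M; right-handed substrate 0.80 M; added ligand 8.7 mM
- red: solid reagent 2.2 equiv; free catalyst 1 mol%; racemization catalyst 0.7 mol%; run made earlier
- ochre: solid reagent 2.2 equiv; free catalyst 1 mol%; racemization catalyst 1.1 mol%; run made earlier
- teal: solid reagent 2.2 equiv; free catalyst 2 mol%; racemization catalyst 0.5 mol%; run made earlier
- flask: solid reagent 2.20 equiv; free catalyst 1 mol%; racemization catalyst 0.5 mol%; time 12 h

| run | time / h | left-handed product / % | right-handed product / % |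
|---|---|---|---|
| red | 1.00 | 10.5 | 6.5 |
| red | 2.50 | 29.7 | 17.7 |
| red | 6.00 | 51.9 | 40.5 |
| red | 15.0 | 52.7 | 46.4 |
| ochre | 4.00 | 43.4 | 28.0 |
| ochre | 8.00 | 53.1 | 40.8 |
| ochre | 10.0 | 54.6 | 43.2 |
| ochre | 15.0 | 53.7 | 44.5 |
| teal | 4.00 | 45.7 | 36.7 |
| teal | 8.00 | 52.6 | 48.3 |
| teal | 10.0 | 50.3 | 49.6 |
| teal | 15.0 | 50.1 | 48.0 |

(readings scatter by 1 percentage point)

- free catalyst is single-handed; left-handed substrate and right-handed substrate are mirror images of each other, charged as a racemate, each of them at the stated concentration
- given per volume of solution although it is solid: solid reagent
- the numbers in the tables scatter with a standard deviation of 1 percentage point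
- at the start none of the solid reagent is in solution
- an excess is the difference of the two amounts in percent of their sum
- an excess is below zero if the other one leads

1. left-handed product and right-handed product together, in percent of the left-handed substrate and right-handed substrate charged together, at 12 h
2. excess of left-handed product over right-handed product in the product at 12 h
3. whether the exchange between left-handed substrate and right-handed substrate keeps pace with the reaction: how far the product's excess at 12 h gets from its value without exchange to its value with instant exchange (above 80% keeps pace, below 20% hardly takes part, else lags behind)

**One molecule.** A substrate molecule has a fork: it becomes product on the free catalyst, or the racemization catalyst turns it into its mirror form. The selectivity factor s, the logarithm of the share of left-handed substrate unreacted over that of the share of right-handed substrate unreacted, tells how many times more readily the left-handed form reacts. As readings, with exchange neglected, the red run at 2.50 h gives 2.06 and the teal run at 4.00 h gives 1.85, so s = 1.96. With the substrate held racemic by instant exchange, the product excess is (s − 1)/(s + 1), here 32.4%: the ceiling.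

**First instants.** None of the solid reagent is in solution at the start. The red run, at the flask's free catalyst loading, already shows left-handed product ahead at 1.00 h, 10.5% against 6.5%.

**The middle.** At 6.00 h the red run holds 51.9% of left-handed product against 40.5% of right-handed product, so about 7.60% of the charge remains as substrate in that run.

**The end.** Both substrates were charged equally, so once both are consumed a product difference counts net crossings. At 15.0 h the excess reads 6.36% in the red run and 9.37% in the ochre run. A straight line through their loadings, this text's own reckoning, gives 4.85% at the flask's 0.5 mol%. That is 15.0% of the ceiling, counted from zero, which is below the 20% mark. The ochre run totals 97.8% at 10.0 h, so the flask should stand near that at 12 h.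

**The forecast.** It gives 98.5% (96% to 100.5%), an excess of 3% (0.5% to 6%), and says the exchange hardly takes part. It reads s as about 1.65 and the ceiling as about 25%, where this text has 1.96 and 32.4%. Its excess lies below 4.85%, since it says of the added ligand and the racemization catalyst that the ligand “may largely titrate it”.

**The flask.** The flask gives 98.7% with an excess of 5.08%, and the exchange hardly takes part.

    partner + free catalyst + right-handed substrate → free catalyst + right-handed product (k = 0.0460 M⁻² s⁻¹)
    racemization catalyst + added ligand ⇌ idle complex, settled at all times (K = 400 M⁻¹)
    solid reagent ⇌ partner, rate k3*(cs3 - [partner]) while solid is left; crystals form when [partner] > cs3 (solubility = 0.680 M, k = 1.90 × 10⁻⁴ s⁻¹)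
    partner + free catalyst + left-handed substrate → free catalyst + left-handed product (k = 0.0930 M⁻² s⁻¹)
    left-handed substrate + racemization catalyst ⇌ right-handed substrate + racemization catalyst, rate k5*[racemization catalyst]*[left-handed substrate] forward; the back reaction follows from the equilibrium constant (k = 0.00690 M⁻¹ s⁻¹)

At 12.0 h, 29.8% of the racemization catalyst is free and 70.2% is idle complex, and the excess has gone 11% of the way to its instant-exchange value. Against the ceiling from s, the flask's excess is 15.7%. The same flask with 0.550 equiv of solid reagent stands at 27.5% at 12.0 h with 0% of that reagent left, and its excess of 29.3% is 90.4% of that ceiling.

The earlier runs and the new flask were generated by integration on assumed constants, and the scatter is random.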